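Everything rests on cutting the epoxycyclohexenone ring back to an achiral 4-silyloxy-4-alkynylcyclohexa-2,5-dienone. With the C2 nitrogen set aside, C4 (carbinol), C5 and C6 (oxirane) of the six-membered ring, numbered from the C1 ketone, are just one epoxidised arm of this mirror-symmetric dienone. A tert-butyl peroxide anion paired with a chiral ammonium cation should epoxidise one of the two enantiotopic enone arms on the face opposite the bulky silyl ether, which closes the oxirane and sets C4, C5 and C6 with the C4 oxygen trans to the epoxide in one operation. The precursor is the quinol tert-butyldimethylsilyl ether whose ethynyl group keeps a triisopropylsilyl cap.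

Key step: step 2

Assumption: either N-benzylcinchonidinium or N-benzylcinchoninium chloride is taken to favour the (4R,5S,6R) epoxide; the pseudo-enantiomer that does so is chosen by trial.
Remark on numbering and configuration: ring atoms are C1 (ketone), C2 (amide carbon), C3, C4 (carbinol), C5 and C6 (oxirane). In the target the C4 hydroxyl is trans to the oxirane oxygen, (4S,5S,6R). The C4 descriptor is R up to the vinylstannane and becomes S in the last step only through a change of CIP priorities; no bond at C4 is touched.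
Remark on design: the ethynyl carbon carries a triisopropylsilyl cap from step 1 to step 8, so that no alkyne C–H meets hydroxide, iodine or copper. The carbon skeleton of the key-step substrate and product is unchanged. The dienone is reached in one step from the commercial quinone monoketal.

Step 1
Reactants: 1 (triisopropylsilyl)acetylene; 2 4,4-dimethoxycyclohexa-2,5-dien-1-one
Product: 6 4-[(tert-butyldimethylsilyl)oxy]-4-[(triisopropylsilyl)ethynyl]cyclohexa-2,5-dien-1-one, via lithium (triisopropylsilyl)acetylide 3 (not isolated), via lithium carbinolate 4 (not isolated), via silyl ether dimethyl ketal 5 (not isolated)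
Conditions: n-BuLi, THF, −78 °C; then 2; then TBSOTf, −78 → 0 °C; then 1 M aq HCl, rt
Reagents that add atoms: tert-butyldimethylsilyl trifluoromethanesulfonate, CC(C)(C)[Si](C)(C)OS(=O)(=O)C(F)(F)F; water, O
Why: 1,2-addition of a lithium acetylide to the ketone of a quinone monoketal is ordinary carbonyl addition, the tertiary lithium alkoxide is silylated in the flask by the silyl triflate, and dilute acid hydrolyses the doubly allylic dimethyl ketal through its oxocarbenium ion much faster than it attacks the tertiary silyl ether or the alkynylsilane; no stereocentre arises because the product has a mirror plane through C1 and C4.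

Step 2
Reactants: 6 4-[(tert-butyldimethylsilyl)oxy]-4-[(triisopropylsilyl)ethynyl]cyclohexa-2,5-dien-1-one
Product: 7 (4R,5S,6R)-4-[(tert-butyldimethylsilyl)oxy]-5,6-epoxy-4-[(triisopropylsilyl)ethynyl]cyclohex-2-en-1-one (silyloxy group trans to the oxirane oxygen)
Conditions: t-BuOOH (1.0 equiv), N-benzylcinchonidinium or N-benzylcinchoninium chloride (10 mol %, pseudo-enantiomer giving 7), aq NaOH, toluene, 0 °C
Reagents that add atoms: tert-butyl hydroperoxide, CC(C)(C)OO
Why: Proposed new method: the tert-butyl peroxide anion, carried into toluene as an ion pair with the cinchona ammonium cation, adds to C5 of one enone arm of 6 to give the C1 enolate, and C6 of that enolate then displaces tert-butoxide from the proximal peroxide oxygen, so that the C5–O and C6–O bonds are made in one Weitz–Scheffer sequence. The closest known reaction type is the cinchona phase-transfer Weitz–Scheffer epoxidation of enones and quinone monoketals; what is new is its use to tell apart the two enantiotopic enone arms of a 4,4-disubstituted cyclohexa-2,5-dienone. The oxirane closes in a 3-exo-tet mode at oxygen and is necessarily cis-fused to the six-membered ring. C5 and C6 are set by attack on the ring face opposite the C4 silyloxy group, favoured by the bulk of the silyl ether against the rod-like alkynyl group and by the Felkin–Anh-type preference for entry antiperiplanar to the C4–O bond, while C4 becomes stereogenic only through the choice of arm, which the chiral cation makes. The step needs arm selectivity (from the catalyst), face selectivity (from the substrate) and mono-epoxidation (from one equivalent of hydroperoxide at 0 °C and stopping short of full conversion), and the hydroxide-stable silyl cap and tertiary silyl ether keep the substrate intact in the basic two-phase medium.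

Step 3
Reactants: 7 (4R,5S,6R)-4-[(tert-butyldimethylsilyl)oxy]-5,6-epoxy-4-[(triisopropylsilyl)ethynyl]cyclohex-2-en-1-one
Product: 8 (4R,5S,6R)-4-[(tert-butyldimethylsilyl)oxy]-5,6-epoxy-2-iodo-4-[(triisopropylsilyl)ethynyl]cyclohex-2-en-1-one
Conditions: I2, pyridine, 4-(dimethylamino)pyridine (cat.), CH2Cl2, 0 °C → rt
Reagents that add atoms: iodine, II
Why: α-Iodination of an enone by the iodine–pyridine method (Baylis–Hillman-type sequence: reversible amine addition at C3, iodination of the enolate at C2, E1cB loss of the amine) can only place iodine at C2 of the one remaining enone, the capped alkyne offers no C–H to iodinate, and C4, C5 and C6 are untouched.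

Step 4
Reactants: 9 4-methylpentanal; 10 triethyl 4-phosphonocrotonate [ethyl (E)-4-(diethoxyphosphoryl)but-2-enoate]
Product: 11 ethyl (2E,4E)-8-methylnona-2,4-dienoate
Conditions: LiOH·H2O, 4 Å molecular sieves, THF, reflux
Reagents that add atoms: none
Why: Vinylogous Horner–Wadsworth–Emmons olefination with the stabilised phosphonate anion forms the new C4=C5 bond as the thermodynamically favoured E isomer, the crotonate alkene stays E, and the mild hydroxide base tolerates the enolisable aldehyde.

Step 5
Reactants: 11 ethyl (2E,4E)-8-methylnona-2,4-dienoate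
Product: 12 (2E,4E)-8-methylnona-2,4-dien-1-ol
Conditions: i-Bu2AlH, CH2Cl2, −78 °C
Reagents that add atoms: none
Why: Hydride reduction of the conjugated ester by i-Bu2AlH proceeds by 1,2-delivery of two hydrides to the dienylic alcohol without touching the diene or its geometry.

Step 6
Reactants: 12 (2E,4E)-8-methylnona-2,4-dien-1-ol; 13 (carbamoylmethylene)triphenylphosphorane
Product: 15 (2E,4E,6E)-10-methylundeca-2,4,6-trienamide, via (2E,4E)-8-methylnona-2,4-dienal 14 (not isolated)
Conditions: MnO2, CH2Cl2, reflux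
Reagents that add atoms: none
Why: Tandem oxidation–Wittig olefination: MnO2 oxidises the allylic-type alcohol to dienal 14, which is trapped as it forms by the amide-stabilised ylide to give the new C2=C3 bond with the E geometry usual for stabilised ylides, so the sensitive dienal is never handled.

Step 7
Reactants: 8 (4R,5S,6R)-4-[(tert-butyldimethylsilyl)oxy]-5,6-epoxy-2-iodo-4-[(triisopropylsilyl)ethynyl]cyclohex-2-en-1-one; 15 (2E,4E,6E)-10-methylundeca-2,4,6-trienamide
Product: 16 (4R,5S,6R)-4-[(tert-butyldimethylsilyl)oxy]-5,6-epoxy-2-{[(2E,4E,6E)-10-methylundeca-2,4,6-trienoyl]amino}-4-[(triisopropylsilyl)ethynyl]cyclohex-2-en-1-one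
Conditions: CuI (10 mol %), N,N'-dimethylethylenediamine (20 mol %), Cs2CO3, THF, 60 °C, dark
Reagents that add atoms: none
Why: Goldberg-type copper-catalysed amidation of a vinyl iodide, a reaction known for α-iodoenones, joins the diamine-ligated copper amidate to the activated C2–I bond with retention at the alkene; the silyl cap excludes copper acetylide chemistry, the silyl ether keeps the C4 oxygen from attacking the oxirane under carbonate, and no stereocentre is involved.

Step 8
Reactants: 16 (4R,5S,6R)-4-[(tert-butyldimethylsilyl)oxy]-5,6-epoxy-2-{[(2E,4E,6E)-10-methylundeca-2,4,6-trienoyl]amino}-4-[(triisopropylsilyl)ethynyl]cyclohex-2-en-1-one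
Product: 17 (4R,5S,6R)-5,6-epoxy-4-ethynyl-4-hydroxy-2-{[(2E,4E,6E)-10-methylundeca-2,4,6-trienoyl]amino}cyclohex-2-en-1-one
Conditions: Bu4NF, AcOH (1:1), THF, 0 °C → rt
Reagents that add atoms: none
Why: Fluoride-induced desilylation cleaves both the alkynyl C–Si and the tertiary O–Si bond, and the acetic acid buffer protonates the C4 alkoxide at once so that it cannot migrate the trans oxirane by Payne rearrangement; the stereocentres are untouched.

Step 9
Reactants: 17 (4R,5S,6R)-5,6-epoxy-4-ethynyl-4-hydroxy-2-{[(2E,4E,6E)-10-methylundeca-2,4,6-trienoyl]amino}cyclohex-2-en-1-one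
Product: 18 (4R,5S,6R)-5,6-epoxy-4-hydroxy-2-{[(2E,4E,6E)-10-methylundeca-2,4,6-trienoyl]amino}-4-[(E)-2-(tributylstannyl)ethenyl]cyclohex-2-en-1-one
Conditions: Bu3SnH (slow addition), PdCl2(PPh3)2 (cat.), THF, 0 °C
Reagents that add atoms: tributyltin hydride, CCCC[SnH](CCCC)CCCC
Why: Palladium-catalysed hydrostannylation adds H and Bu3Sn syn across the terminal alkyne with tin at the terminal carbon, away from the fully substituted C4, which gives the E vinylstannane; the alkyne should react far faster than the hindered α-amido enone or the trienamide when the hydride is added slowly in the cold.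

Step 10
Reactants: 19 ethyl (E)-4-oxobut-2-enoate
Product: 20 ethyl (2E,4E)-5-iodopenta-2,4-dienoate
Conditions: CHI3, CrCl2, THF, 0 °C
Reagents that add atoms: iodoform, IC(I)I
Why: Takai olefination: the geminal dichromium species from iodoform and CrCl2 adds to the aldehyde and eliminates to the E vinyl iodide, while the ester-bearing alkene keeps its E geometry.

Step 11
Reactants: 20 ethyl (2E,4E)-5-iodopenta-2,4-dienoate
Product: 21 (2E,4E)-5-iodopenta-2,4-dienoic acid
Conditions: LiOH, THF/H2O, 0 °C → rt; then aq HCl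
Reagents that add atoms: lithium hydroxide, [Li+].[OH-]
Why: Saponification (acyl substitution by hydroxide) of the ethyl ester in the cold leaves the vinylic iodide and the diene geometry intact, and acidification liberates the acid.

Step 12
Reactants: 22 cyclopentane-1,3-dione
Product: 23 2-(hydroxyimino)cyclopentane-1,3-dione
Conditions: NaNO2, aq HCl, 0 °C
Reagents that add atoms: sodium nitrite, [Na+].[O-]N=O
Why: C-Nitrosation of the enol of the 1,3-dione at its doubly activated C2 by nitrous acid made in the flask, followed by tautomerisation of the nitroso compound to the oxime.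

Step 13
Reactants: 23 2-(hydroxyimino)cyclopentane-1,3-dione
Product: 24 2-amino-3-hydroxycyclopent-2-en-1-one hydrochloride
Conditions: H2 (1 atm), Pd/C, HCl, MeOH, rt
Reagents that add atoms: hydrogen chloride, Cl
Why: Catalytic hydrogenation of the oxime cleaves the N–O bond and saturates C=N to the primary amine, which is caught as the hydrochloride of its enol form and so kept from self-condensation.

Step 14
Reactants: 21 (2E,4E)-5-iodopenta-2,4-dienoic acid; 24 2-amino-3-hydroxycyclopent-2-en-1-one hydrochloride
Product: 26 (2E,4E)-N-(2-hydroxy-5-oxocyclopent-1-en-1-yl)-5-iodopenta-2,4-dienamide, via (2E,4E)-5-iodopenta-2,4-dienoyl chloride 25 (not isolated)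
Conditions: (COCl)2, DMF (cat.), CH2Cl2, 0 °C → rt; then 24, pyridine, CH2Cl2/DMF, 0 °C → rt
Reagents that add atoms: none
Why: Acid chloride formation (Vilsmeier-type activation by DMF) and Schotten–Baumann-type N-acylation of the amine freed by pyridine give the amide, and any O-acyl enol ester is a labile vinylogous anhydride that passes its acyl group to nitrogen or is cleaved on bicarbonate work-up.

Step 15
Reactants: 18 (4R,5S,6R)-5,6-epoxy-4-hydroxy-2-{[(2E,4E,6E)-10-methylundeca-2,4,6-trienoyl]amino}-4-[(E)-2-(tributylstannyl)ethenyl]cyclohex-2-en-1-one; 26 (2E,4E)-N-(2-hydroxy-5-oxocyclopent-1-en-1-yl)-5-iodopenta-2,4-dienamide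
Product: 27 (4S,5S,6R)-5,6-epoxy-4-hydroxy-4-{(1E,3E,5E)-7-[(2-hydroxy-5-oxocyclopent-1-en-1-yl)amino]-7-oxohepta-1,3,5-trien-1-yl}-2-{[(2E,4E,6E)-10-methylundeca-2,4,6-trienoyl]amino}cyclohex-2-en-1-one (target CNP0304685.4)
Conditions: PdCl2(MeCN)2 (cat.), DMF, rt, dark
Reagents that add atoms: none
Why: Stille coupling (oxidative addition of zerovalent palladium into the dienyl C–I bond, transmetallation from the vinylstannane, reductive elimination) joins the two sp2 carbons with retention of both alkene geometries under neutral conditions that the free tertiary alcohol, the oxirane, the enol and both amides tolerate; the three stereocentres are not affected.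

Compound list
1 | (triisopropylsilyl)acetylene | C#C[Si](C(C)C)(C(C)C)C(C)C | starting material
2 | 4,4-dimethoxycyclohexa-2,5-dien-1-one | COC1(OC)C=CC(=O)C=C1 | starting material
3 | lithium (triisopropylsilyl)acetylide (formed in the flask) | [Li]C#C[Si](C(C)C)(C(C)C)C(C)C | intermediate
4 | lithium 4,4-dimethoxy-1-[(triisopropylsilyl)ethynyl]cyclohexa-2,5-dien-1-olate (formed in the flask) | [Li]OC1(C#C[Si](C(C)C)(C(C)C)C(C)C)C=CC(OC)(OC)C=C1 | intermediate
5 | tert-butyl({4,4-dimethoxy-1-[(triisopropylsilyl)ethynyl]cyclohexa-2,5-dien-1-yl}oxy)dimethylsilane (formed in the flask) | COC1(OC)C=CC(O[Si](C)(C)C(C)(C)C)(C#C[Si](C(C)C)(C(C)C)C(C)C)C=C1 | intermediate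
6 | 4-[(tert-butyldimethylsilyl)oxy]-4-[(triisopropylsilyl)ethynyl]cyclohexa-2,5-dien-1-one (achiral) | O=C1C=CC(O[Si](C)(C)C(C)(C)C)(C#C[Si](C(C)C)(C(C)C)C(C)C)C=C1 | intermediate
7 | (4R,5S,6R)-4-[(tert-butyldimethylsilyl)oxy]-5,6-epoxy-4-[(triisopropylsilyl)ethynyl]cyclohex-2-en-1-one | C1=C[C@@](O[Si](C)(C)C(C)(C)C)(C#C[Si](C(C)C)(C(C)C)C(C)C)[C@H]2O[C@H]2C1=O | intermediate
8 | (4R,5S,6R)-4-[(tert-butyldimethylsilyl)oxy]-5,6-epoxy-2-iodo-4-[(triisopropylsilyl)ethynyl]cyclohex-2-en-1-one | IC1=C[C@@](O[Si](C)(C)C(C)(C)C)(C#C[Si](C(C)C)(C(C)C)C(C)C)[C@H]2O[C@H]2C1=O | intermediate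
9 | 4-methylpentanal | CC(C)CCC=O | starting material
10 | triethyl 4-phosphonocrotonate | CCOC(=O)/C=C/CP(=O)(OCC)OCC | starting material
11 | ethyl (2E,4E)-8-methylnona-2,4-dienoate | CC(C)CC/C=C/C=C/C(=O)OCC | intermediate
12 | (2E,4E)-8-methylnona-2,4-dien-1-ol | CC(C)CC/C=C/C=C/CO | intermediate
13 | (carbamoylmethylene)triphenylphosphorane | NC(=O)C=P(c1ccccc1)(c1ccccc1)c1ccccc1 | starting material
14 | (2E,4E)-8-methylnona-2,4-dienal (formed in the flask) | CC(C)CC/C=C/C=C/C=O | intermediate
15 | (2E,4E,6E)-10-methylundeca-2,4,6-trienamide | CC(C)CC/C=C/C=C/C=C/C(N)=O | intermediate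
16 | (4R,5S,6R)-4-[(tert-butyldimethylsilyl)oxy]-5,6-epoxy-2-{[(2E,4E,6E)-10-methylundeca-2,4,6-trienoyl]amino}-4-[(triisopropylsilyl)ethynyl]cyclohex-2-en-1-one | CC(C)CC/C=C/C=C/C=C/C(=O)NC1=C[C@@](O[Si](C)(C)C(C)(C)C)(C#C[Si](C(C)C)(C(C)C)C(C)C)[C@H]2O[C@H]2C1=O | intermediate
17 | (4R,5S,6R)-5,6-epoxy-4-ethynyl-4-hydroxy-2-{[(2E,4E,6E)-10-methylundeca-2,4,6-trienoyl]amino}cyclohex-2-en-1-one | CC(C)CC/C=C/C=C/C=C/C(=O)NC1=C[C@@](O)(C#C)[C@H]2O[C@H]2C1=O | intermediate
18 | (4R,5S,6R)-5,6-epoxy-4-hydroxy-2-{[(2E,4E,6E)-10-methylundeca-2,4,6-trienoyl]amino}-4-[(E)-2-(tributylstannyl)ethenyl]cyclohex-2-en-1-one | CC(C)CC/C=C/C=C/C=C/C(=O)NC1=C[C@@](O)(/C=C/[Sn](CCCC)(CCCC)CCCC)[C@H]2O[C@H]2C1=O | intermediate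
19 | ethyl (E)-4-oxobut-2-enoate | CCOC(=O)/C=C/C=O | starting material
20 | ethyl (2E,4E)-5-iodopenta-2,4-dienoate | CCOC(=O)/C=C/C=C/I | intermediate
21 | (2E,4E)-5-iodopenta-2,4-dienoic acid | OC(=O)/C=C/C=C/I | intermediate
22 | cyclopentane-1,3-dione | O=C1CCC(=O)C1 | starting material
23 | 2-(hydroxyimino)cyclopentane-1,3-dione | ON=C1C(=O)CCC1=O | intermediate
24 | 2-amino-3-hydroxycyclopent-2-en-1-one hydrochloride | Cl.NC1=C(O)CCC1=O | intermediate
25 | (2E,4E)-5-iodopenta-2,4-dienoyl chloride (formed in the flask) | ClC(=O)/C=C/C=C/I | intermediate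
26 | (2E,4E)-N-(2-hydroxy-5-oxocyclopent-1-en-1-yl)-5-iodopenta-2,4-dienamide | I/C=C/C=C/C(=O)NC1=C(O)CCC1=O | intermediate
27 | (4S,5S,6R)-5,6-epoxy-4-hydroxy-4-{(1E,3E,5E)-7-[(2-hydroxy-5-oxocyclopent-1-en-1-yl)amino]-7-oxohepta-1,3,5-trien-1-yl}-2-{[(2E,4E,6E)-10-methylundeca-2,4,6-trienoyl]amino}cyclohex-2-en-1-one | CC(C)CC/C=C/C=C/C=C/C(=O)NC1=C[C@@](O)(/C=C/C=C/C=C/C(=O)NC2=C(O)CCC2=O)[C@H]2O[C@H]2C1=O | target

Total step count: 15.
Longest linear sequence: 7 steps (steps 1, 2, 3, 7, 8, 9 and 15).

Steps most likely to fail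

1. Step 2 (proposed new method). The ion pair may discriminate poorly between the two enantiotopic enone arms, so that enantiomeric purity is low; face selectivity may erode, or a second epoxidation may follow. Fallback, setting out from 6 and returning at 7: arm selection is given up. Achiral Weitz–Scheffer epoxidation (t-BuOOH, benzyltrimethylammonium hydroxide, THF, 0 °C), a known reaction of cross-conjugated cyclohexadienones, should still enter anti to the silyl ether. It would give 7 as a racemate with its mirror image, (4S,5R,6S)-4-[(tert-butyldimethylsilyl)oxy]-5,6-epoxy-4-[(triisopropylsilyl)ethynyl]cyclohex-2-en-1-one F1. Preparative chromatography on a chiral stationary phase (amylose carbamate type, supercritical CO2 with an alcohol) then separates the two, and 7 goes on to step 3.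

2. Step 7. Coupling at the C2–I bond, which sits next to the fully substituted C4, may be slow with a weakly nucleophilic conjugated primary amide. Carbonate or the diamine may meanwhile degrade the epoxy ketone, or reductive loss of iodine may compete. Fallback, setting out from 8 (and from 12) and returning at 16: nitrogen is brought in as a small nucleophile at room temperature and acylated afterwards.
   - CuI-catalysed azidation of the vinyl iodide (NaN3, sodium ascorbate, N,N'-dimethylethylenediamine, EtOH/H2O, rt) gives (4R,5S,6R)-2-azido-4-[(tert-butyldimethylsilyl)oxy]-5,6-epoxy-4-[(triisopropylsilyl)ethynyl]cyclohex-2-en-1-one F2.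
   - Staudinger reduction (PMe3, THF; then H2O) gives (4R,5S,6R)-2-amino-4-[(tert-butyldimethylsilyl)oxy]-5,6-epoxy-4-[(triisopropylsilyl)ethynyl]cyclohex-2-en-1-one F3.
   - Separately, dienal 14, now isolated after MnO2 oxidation of 12, undergoes Knoevenagel–Doebner condensation with malonic acid (pyridine, piperidine cat., 80 °C) to (2E,4E,6E)-10-methylundeca-2,4,6-trienoic acid F4.
   - (COCl)2 with catalytic DMF turns this into (2E,4E,6E)-10-methylundeca-2,4,6-trienoyl chloride F5.
   - N-Acylation of the amino enone with this chloride (pyridine, 4-(dimethylamino)pyridine, CH2Cl2, 0 °C) gives 16.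

3. Step 8. Cleavage of the tertiary silyl ether may lag behind that of the alkynylsilane. Once the C4 oxygen is free in a fluoride medium, epoxide migration (Payne rearrangement) or breakdown of the epoxy ketone may set in. Fallback, setting out from 16 and returning at 27: only the alkyne is uncapped and the silyl ether is carried to the end.
   - AgF (MeCN, rt, dark; then dilute HCl) removes the triisopropylsilyl group chemoselectively to give (4R,5S,6R)-4-[(tert-butyldimethylsilyl)oxy]-5,6-epoxy-4-ethynyl-2-{[(2E,4E,6E)-10-methylundeca-2,4,6-trienoyl]amino}cyclohex-2-en-1-one F6.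
   - Hydrostannylation as in step 9 gives (4R,5S,6R)-4-[(tert-butyldimethylsilyl)oxy]-5,6-epoxy-2-{[(2E,4E,6E)-10-methylundeca-2,4,6-trienoyl]amino}-4-[(E)-2-(tributylstannyl)ethenyl]cyclohex-2-en-1-one F7.
   - Stille coupling with 26 as in step 15 gives the O-tert-butyldimethylsilyl ether of the target F8.
   - HF·pyridine buffered with pyridine (THF, 0 °C) frees the tertiary alcohol under non-basic conditions and gives 27.

Further compounds
F1 | step 2 | (4S,5R,6S)-4-[(tert-butyldimethylsilyl)oxy]-5,6-epoxy-4-[(triisopropylsilyl)ethynyl]cyclohex-2-en-1-one (enantiomer of 7) | C1=C[C@](O[Si](C)(C)C(C)(C)C)(C#C[Si](C(C)C)(C(C)C)C(C)C)[C@@H]2O[C@@H]2C1=O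
F2 | step 7 | (4R,5S,6R)-2-azido-4-[(tert-butyldimethylsilyl)oxy]-5,6-epoxy-4-[(triisopropylsilyl)ethynyl]cyclohex-2-en-1-one | [N-]=[N+]=NC1=C[C@@](O[Si](C)(C)C(C)(C)C)(C#C[Si](C(C)C)(C(C)C)C(C)C)[C@H]2O[C@H]2C1=O
F3 | step 7 | (4R,5S,6R)-2-amino-4-[(tert-butyldimethylsilyl)oxy]-5,6-epoxy-4-[(triisopropylsilyl)ethynyl]cyclohex-2-en-1-one | NC1=C[C@@](O[Si](C)(C)C(C)(C)C)(C#C[Si](C(C)C)(C(C)C)C(C)C)[C@H]2O[C@H]2C1=O
F4 | step 7 | (2E,4E,6E)-10-methylundeca-2,4,6-trienoic acid | CC(C)CC/C=C/C=C/C=C/C(O)=O
F5 | step 7 | (2E,4E,6E)-10-methylundeca-2,4,6-trienoyl chloride | CC(C)CC/C=C/C=C/C=C/C(Cl)=O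
F6 | step 8 | (4R,5S,6R)-4-[(tert-butyldimethylsilyl)oxy]-5,6-epoxy-4-ethynyl-2-{[(2E,4E,6E)-10-methylundeca-2,4,6-trienoyl]amino}cyclohex-2-en-1-one | CC(C)CC/C=C/C=C/C=C/C(=O)NC1=C[C@@](O[Si](C)(C)C(C)(C)C)(C#C)[C@H]2O[C@H]2C1=O
F7 | step 8 | (4R,5S,6R)-4-[(tert-butyldimethylsilyl)oxy]-5,6-epoxy-2-{[(2E,4E,6E)-10-methylundeca-2,4,6-trienoyl]amino}-4-[(E)-2-(tributylstannyl)ethenyl]cyclohex-2-en-1-one | CC(C)CC/C=C/C=C/C=C/C(=O)NC1=C[C@@](O[Si](C)(C)C(C)(C)C)(/C=C/[Sn](CCCC)(CCCC)CCCC)[C@H]2O[C@H]2C1=O
F8 | step 8 | (4S,5S,6R)-4-[(tert-butyldimethylsilyl)oxy]-5,6-epoxy-4-{(1E,3E,5E)-7-[(2-hydroxy-5-oxocyclopent-1-en-1-yl)amino]-7-oxohepta-1,3,5-trien-1-yl}-2-{[(2E,4E,6E)-10-methylundeca-2,4,6-trienoyl]amino}cyclohex-2-en-1-one | CC(C)CC/C=C/C=C/C=C/C(=O)NC1=C[C@@](O[Si](C)(C)C(C)(C)C)(/C=C/C=C/C=C/C(=O)NC2=C(O)CCC2=O)[C@H]2O[C@H]2C1=O
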